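The plan rests on disconnecting the C4=C5 alkene of the cyclohexene ring. In the target, C6 of this ring is bonded to two alkenyl carbons, C5 of the ring alkene and the α-carbon of the styryl group; while both are still vinyl groups, C6 is not a stereocentre. Ring-closing metathesis of one of these diastereotopic vinyl groups with the isopropenyl group on C3a closes the six-membered ring, forms C4=C5 and creates the C6 stereocentre in one operation. The precursor is an all-trans cyclopentene (C3 methyl, C3a isopropenyl, C7a side chain) whose side chain is quaternary C7 (methyl, ester) joined to the ethyl divinyl carbon C6, assembled by an Ireland–Claisen rearrangement; a Heck arylation then adds phenyl.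

Key step: step 11

Assumption: (R)-4-methylcyclopent-2-en-1-one and ethyl (2S)-2-(triflyloxy)propanoate are taken as purchasable building blocks; atom labels C1–C7a follow the indene numbering of the target in every intermediate.

Step 1
Reactants: 1 (R)-4-methylcyclopent-2-en-1-one; 2 isopropenylmagnesium bromide
Product: 4 trimethyl{[(3S,4R)-4-methyl-3-(prop-1-en-2-yl)cyclopent-1-en-1-yl]oxy}silane, via bromomagnesium enolate 3 (not isolated)
Conditions: 2, CuBr·SMe2 (10 mol%), TMSCl, THF, −78 °C; Et3N, cold aq. NaHCO3 work-up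
Reagents that add atoms: isopropenylmagnesium bromide (2), C=C(C)[Mg]Br; chlorotrimethylsilane, C[Si](C)(C)Cl
Why: Copper-catalysed, TMSCl-accelerated conjugate addition of the Grignard reagent delivers the isopropenyl group to C3a on the face anti to the C3 methyl group, and O-silylation of the enolate fixes its regiochemistry at C1=C7a.

Step 2
Reactants: 4 trimethyl{[(3S,4R)-4-methyl-3-(prop-1-en-2-yl)cyclopent-1-en-1-yl]oxy}silane; 5 ethyl (2S)-2-{[(trifluoromethyl)sulfonyl]oxy}propanoate
Product: 7 ethyl (2S)-2-[(1S,2S,3R)-3-methyl-5-oxo-2-(prop-1-en-2-yl)cyclopentyl]propanoate, via lithium enolate 6 (not isolated)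
Conditions: MeLi, THF, 0 °C; then 5, −78 → −30 °C
Reagents that add atoms: ethyl (2S)-2-{[(trifluoromethyl)sulfonyl]oxy}propanoate (5), CCOC(=O)[C@H](C)OS(=O)(=O)C(F)(F)F
Why: Methyllithium cleaves the silyl enol ether to the regiodefined lithium enolate, which is C-alkylated by the α-triflyloxy ester in an SN2 reaction (inversion at the propanoate carbon) on the face anti to the neighbouring isopropenyl group, giving the 2,3-trans ketone that is also the thermodynamically favoured epimer at C7a.

Step 3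
Reactants: 7 ethyl (2S)-2-[(1S,2S,3R)-3-methyl-5-oxo-2-(prop-1-en-2-yl)cyclopentyl]propanoate
Product: 9 ethyl (2S)-2-[(1S,4S,5S)-4-methyl-5-(prop-1-en-2-yl)-2-{[(trifluoromethyl)sulfonyl]oxy}cyclopent-2-en-1-yl]propanoate, via potassium enolate 8 (not isolated)
Conditions: KHMDS, THF, −78 °C; PhNTf2, −78 → 0 °C; cold dilute HCl work-up
Reagents that add atoms: N-phenylbis(trifluoromethanesulfonimide), O=S(=O)(N(c1ccccc1)S(=O)(=O)C(F)(F)F)C(F)(F)F
Why: Kinetic deprotonation by the bulky amide base occurs at the unhindered C2 methylene and not at the substituted C7a–H or the much less acidic ester α-H, and O-triflation of this enolate gives the C1=C2 enol triflate.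

Step 4
Reactants: 9 ethyl (2S)-2-[(1S,4S,5S)-4-methyl-5-(prop-1-en-2-yl)-2-{[(trifluoromethyl)sulfonyl]oxy}cyclopent-2-en-1-yl]propanoate; 10 ethylmagnesium bromide
Product: 11 ethyl (2S)-2-[(1S,4R,5S)-2-ethyl-4-methyl-5-(prop-1-en-2-yl)cyclopent-2-en-1-yl]propanoate
Conditions: 10, Fe(acac)3 (5 mol%), THF/NMP, −30 °C
Reagents that add atoms: ethylmagnesium bromide (10), CC[Mg]Br
Why: Iron-catalysed Kumada-type cross-coupling of alkenyl triflates with alkyl Grignard reagents is fast at low temperature, so the ethyl group is placed on C1 without attack on the ester and without loss of the alkyl group by β-hydride elimination.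

Step 5
Reactants: 11 ethyl (2S)-2-[(1S,4R,5S)-2-ethyl-4-methyl-5-(prop-1-en-2-yl)cyclopent-2-en-1-yl]propanoate
Product: 13 (2S)-2-[(1S,4R,5S)-2-ethyl-4-methyl-5-(prop-1-en-2-yl)cyclopent-2-en-1-yl]propanoic acid, via lithium carboxylate 12 (not isolated)
Conditions: LiOH·H2O, THF/MeOH/H2O, 50 °C; then cold 1 M HCl
Reagents that add atoms: lithium hydroxide, [Li+].[OH-]
Why: Ordinary saponification of an ethyl ester by acyl attack; any epimerisation at the propanoate α-carbon would be harmless because this centre is planarised in step 9.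

Step 6
Reactants: 14 pent-2-yn-1-ol
Product: 16 (2Z)-3-iodopent-2-en-1-ol, via cyclic vinylalanate 15 (not isolated)
Conditions: NaAlH2(OCH2CH2OMe)2 (Red-Al), THF, 0 °C → rt; EtOAc; I2, −78 → 0 °C; aqueous work-up
Reagents that add atoms: iodine, II
Why: Hydroxyl-directed trans-hydroalumination of the propargylic alcohol places aluminium on C3 in a five-membered alanate, and iodinolysis of the C–Al bond with retention gives the Z-iodoalkene.

Step 7
Reactants: 16 (2Z)-3-iodopent-2-en-1-ol; 17 4,4,5,5-tetramethyl-2-vinyl-1,3,2-dioxaborolane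
Product: 18 (2Z)-3-ethylpenta-2,4-dien-1-ol
Conditions: Pd(dppf)Cl2 (3 mol%), K2CO3, 1,4-dioxane/H2O, 70 °C
Reagents that add atoms: 4,4,5,5-tetramethyl-2-vinyl-1,3,2-dioxaborolane (17), C=CB1OC(C)(C)C(C)(C)O1
Why: Suzuki–Miyaura coupling of the alkenyl iodide with the vinylboronate proceeds with retention of alkene geometry and tolerates the free allylic alcohol.

Step 8
Reactants: 13 (2S)-2-[(1S,4R,5S)-2-ethyl-4-methyl-5-(prop-1-en-2-yl)cyclopent-2-en-1-yl]propanoic acid; 18 (2Z)-3-ethylpenta-2,4-dien-1-ol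
Product: 19 (2Z)-3-ethylpenta-2,4-dien-1-yl (2S)-2-[(1S,4R,5S)-2-ethyl-4-methyl-5-(prop-1-en-2-yl)cyclopent-2-en-1-yl]propanoate
Conditions: DCC, DMAP (cat.), CH2Cl2, 0 °C → rt
Reagents that add atoms: (2Z)-3-ethylpenta-2,4-dien-1-ol (18), OC/C=C(\C=C)CC
Why: Steglich esterification of an unhindered primary allylic alcohol under neutral conditions that leave the acid-sensitive diene untouched.

Step 9
Reactants: 19 (2Z)-3-ethylpenta-2,4-dien-1-yl (2S)-2-[(1S,4R,5S)-2-ethyl-4-methyl-5-(prop-1-en-2-yl)cyclopent-2-en-1-yl]propanoate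
Product: 22 (2R)-3-ethenyl-3-ethyl-2-[(1R,4R,5S)-2-ethyl-4-methyl-5-(prop-1-en-2-yl)cyclopent-2-en-1-yl]-2-methylpent-4-enoic acid, via silyl ketene acetal 20 (not isolated), via trimethylsilyl ester 21 (not isolated)
Conditions: LDA, TMSCl/Et3N, THF, −78 °C → rt, then 65 °C; H2O/MeOH, pH 4 work-up
Reagents that add atoms: none
Why: Ireland–Claisen rearrangement, in which the silyl ketene acetal undergoes a [3,3]-sigmatropic shift that bonds C7 to the fully substituted dienyl terminus and so creates both quaternary carbons; C6 is not stereogenic (two vinyl groups), so only the π-face of C7 counts, and with C7a–H eclipsing the ketene acetal to avoid A1,3 strain the in-plane ethyl group on C1 shields one face while the other is flanked only by H-3a (the isopropenyl group is trans), so that C6 should add anti to C1 and give the required configuration at C7.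

Step 10
Reactants: 22 (2R)-3-ethenyl-3-ethyl-2-[(1R,4R,5S)-2-ethyl-4-methyl-5-(prop-1-en-2-yl)cyclopent-2-en-1-yl]-2-methylpent-4-enoic acid
Product: 24 methyl (2R)-3-ethenyl-3-ethyl-2-[(1R,4R,5S)-2-ethyl-4-methyl-5-(prop-1-en-2-yl)cyclopent-2-en-1-yl]-2-methylpent-4-enoate, via potassium carboxylate 23 (not isolated)
Conditions: MeI, K2CO3, DMF, rt
Reagents that add atoms: iodomethane, CI
Why: O-Alkylation of the carboxylate (SN2 at iodomethane) is indifferent to the crowding around the acyl carbon that would hamper esterification by acyl substitution.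

Step 11
Reactants: 24 methyl (2R)-3-ethenyl-3-ethyl-2-[(1R,4R,5S)-2-ethyl-4-methyl-5-(prop-1-en-2-yl)cyclopent-2-en-1-yl]-2-methylpent-4-enoate
Product: 25 methyl (3R,3aS,6S,7R,7aR)-6-ethenyl-1,6-diethyl-3,4,7-trimethyl-3a,6,7,7a-tetrahydro-3H-indene-7-carboxylate
Conditions: (H2IMes)Cl2Ru=CH(2-iPrOC6H4) (10 mol%), toluene (2 mM), 80 °C, argon purge
Reagents that add atoms: none
Why: A ruthenium alkylidene formed at one of the two monosubstituted vinyl groups on C6 adds to the 1,1-disubstituted isopropenyl alkene in a [2+2] step, and cycloreversion of the ruthenacyclobutane releases the trisubstituted C4=C5 alkene and ethene. The closest known reaction type is diastereotopic-group-selective ring-closing metathesis of a prochiral divinyl carbon, here a quaternary one. The six-membered ring C3a–C4–C5–C6–C7–C7a is closed by forming the endocyclic C4=C5 bond, both new alkene carbons lying in the ring. The only new stereocentre, C6, is controlled by the C7 and C7a centres: the trans relationship at C3a/C7a forces a chair-like closure with C7–CH3 axial and the ester equatorial, and the vinyl group left behind must be either pseudoaxial (syn to the ester, anti to C7–CH3) or pseudoequatorial (gauche to both C7 substituents), the flat vinyl group being expected to take the pseudoaxial site more readily than ethyl, which gives the required 6S configuration. The step needs group selectivity between the vinyl groups; since the two alkylidenes should exchange through ethene faster than the slow closure onto a 1,1-disubstituted alkene, the ratio should reflect these two closure transition states and can be adjusted through the size of the NHC ligand. Site selectivity is secured by the substrate, because the trisubstituted C1=C2 ring alkene and the isopropenyl group do not load the catalyst and high dilution suppresses cross-metathesis.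

Step 12
Reactants: 25 methyl (3R,3aS,6S,7R,7aR)-6-ethenyl-1,6-diethyl-3,4,7-trimethyl-3a,6,7,7a-tetrahydro-3H-indene-7-carboxylate; 26 iodobenzene
Product: 27 methyl (3R,3aS,6S,7R,7aR)-1,6-diethyl-3,4,7-trimethyl-6-[(E)-2-phenylethenyl]-3a,6,7,7a-tetrahydro-3H-indene-7-carboxylate
Conditions: PhI, Pd(OAc)2 (5 mol%), n-Bu4NCl, NaHCO3, DMF, 80 °C
Reagents that add atoms: iodobenzene (26), Ic1ccccc1
Why: Heck arylation, in which phenylpalladium adds to the only monosubstituted alkene with phenyl on the terminal carbon, and syn β-hydride elimination, possible only toward the benzylic carbon because C6 is quaternary, gives the E-styrene without double-bond migration.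

Step 13
Reactants: 27 methyl (3R,3aS,6S,7R,7aR)-1,6-diethyl-3,4,7-trimethyl-6-[(E)-2-phenylethenyl]-3a,6,7,7a-tetrahydro-3H-indene-7-carboxylate
Product: 29 24-nor-spiculoic acid B [(3R,3aS,6S,7R,7aR)-1,6-diethyl-3,4,7-trimethyl-6-[(E)-2-phenylethenyl]-3a,6,7,7a-tetrahydro-3H-indene-7-carboxylic acid], via sodium carboxylate 28 (not isolated)
Conditions: NaSEt, DMF, 90 °C, argon; then cold 1 M HCl
Reagents that add atoms: none
Why: The methyl ester on quaternary C7 is too hindered for acyl attack and is therefore cleaved by SN2 demethylation with thiolate at the methyl carbon, which touches neither the stereocentres nor the alkenes, and acidification gives the acid.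

Compound list
1 | (R)-4-methylcyclopent-2-en-1-one | O=C1C[C@@H](C)C=C1 | starting material
2 | isopropenylmagnesium bromide (prop-1-en-2-ylmagnesium bromide) | C=C(C)[Mg]Br | starting material
3 | bromomagnesium (3S,4R)-4-methyl-3-(prop-1-en-2-yl)cyclopent-1-en-1-olate (not isolated) | Br[Mg]OC1=C[C@@H](C(C)=C)[C@H](C)C1 | intermediate
4 | trimethyl{[(3S,4R)-4-methyl-3-(prop-1-en-2-yl)cyclopent-1-en-1-yl]oxy}silane | C[Si](C)(C)OC1=C[C@@H](C(C)=C)[C@H](C)C1 | intermediate
5 | ethyl (2S)-2-{[(trifluoromethyl)sulfonyl]oxy}propanoate | CCOC(=O)[C@H](C)OS(=O)(=O)C(F)(F)F | starting material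
6 | lithium (3S,4R)-4-methyl-3-(prop-1-en-2-yl)cyclopent-1-en-1-olate (not isolated) | [Li]OC1=C[C@@H](C(C)=C)[C@H](C)C1 | intermediate
7 | ethyl (2S)-2-[(1S,2S,3R)-3-methyl-5-oxo-2-(prop-1-en-2-yl)cyclopentyl]propanoate | O=C1C[C@@H](C)[C@H](C(C)=C)[C@H]1[C@H](C)C(=O)OCC | intermediate
8 | potassium C1=C2 enolate of 7 (O–K on C1; ring and side-chain configuration as in 7; not isolated) | [K]OC1=C[C@@H](C)[C@H](C(C)=C)[C@H]1[C@H](C)C(=O)OCC | intermediate
9 | ethyl (2S)-2-[(1S,4S,5S)-4-methyl-5-(prop-1-en-2-yl)-2-{[(trifluoromethyl)sulfonyl]oxy}cyclopent-2-en-1-yl]propanoate | O=S(=O)(OC1=C[C@@H](C)[C@H](C(C)=C)[C@H]1[C@H](C)C(=O)OCC)C(F)(F)F | intermediate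
10 | ethylmagnesium bromide | CC[Mg]Br | starting material
11 | ethyl (2S)-2-[(1S,4R,5S)-2-ethyl-4-methyl-5-(prop-1-en-2-yl)cyclopent-2-en-1-yl]propanoate | CCC1=C[C@@H](C)[C@H](C(C)=C)[C@H]1[C@H](C)C(=O)OCC | intermediate
12 | lithium (2S)-2-[(1S,4R,5S)-2-ethyl-4-methyl-5-(prop-1-en-2-yl)cyclopent-2-en-1-yl]propanoate (not isolated) | [Li+].CCC1=C[C@@H](C)[C@H](C(C)=C)[C@H]1[C@H](C)C([O-])=O | intermediate
13 | (2S)-2-[(1S,4R,5S)-2-ethyl-4-methyl-5-(prop-1-en-2-yl)cyclopent-2-en-1-yl]propanoic acid | CCC1=C[C@@H](C)[C@H](C(C)=C)[C@H]1[C@H](C)C(=O)O | intermediate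
14 | pent-2-yn-1-ol | CCC#CCO | starting material
15 | sodium 3-ethyl-2,2-bis(2-methoxyethoxy)-2,5-dihydro-1,2-oxaluminol-2-uide (cyclic vinylalanate; not isolated) | [Na+].CCC1=CCO[Al-]1(OCCOC)OCCOC | intermediate
16 | (2Z)-3-iodopent-2-en-1-ol | OC/C=C(\I)CC | intermediate
17 | 4,4,5,5-tetramethyl-2-vinyl-1,3,2-dioxaborolane | C=CB1OC(C)(C)C(C)(C)O1 | starting material
18 | (2Z)-3-ethylpenta-2,4-dien-1-ol | OC/C=C(\C=C)CC | intermediate
19 | (2Z)-3-ethylpenta-2,4-dien-1-yl (2S)-2-[(1S,4R,5S)-2-ethyl-4-methyl-5-(prop-1-en-2-yl)cyclopent-2-en-1-yl]propanoate | CCC1=C[C@@H](C)[C@H](C(C)=C)[C@H]1[C@H](C)C(=O)OC/C=C(\C=C)CC | intermediate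
20 | trimethylsilyl ketene acetal of 19 (C7=C(OSiMe3)O-dienyl; ketene acetal geometry not defined; not isolated) | CCC1=C[C@@H](C)[C@H](C(C)=C)[C@H]1C(C)=C(O[Si](C)(C)C)OC/C=C(\C=C)CC | intermediate
21 | trimethylsilyl ester of 22 (not isolated) | CCC1=C[C@@H](C)[C@H](C(C)=C)[C@H]1[C@@](C)(C(=O)O[Si](C)(C)C)C(CC)(C=C)C=C | intermediate
22 | (2R)-3-ethenyl-3-ethyl-2-[(1R,4R,5S)-2-ethyl-4-methyl-5-(prop-1-en-2-yl)cyclopent-2-en-1-yl]-2-methylpent-4-enoic acid | CCC1=C[C@@H](C)[C@H](C(C)=C)[C@H]1[C@@](C)(C(=O)O)C(CC)(C=C)C=C | intermediate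
23 | potassium salt of 22 (not isolated) | [K+].CCC1=C[C@@H](C)[C@H](C(C)=C)[C@H]1[C@@](C)(C([O-])=O)C(CC)(C=C)C=C | intermediate
24 | methyl (2R)-3-ethenyl-3-ethyl-2-[(1R,4R,5S)-2-ethyl-4-methyl-5-(prop-1-en-2-yl)cyclopent-2-en-1-yl]-2-methylpent-4-enoate (key-step precursor) | CCC1=C[C@@H](C)[C@H](C(C)=C)[C@H]1[C@@](C)(C(=O)OC)C(CC)(C=C)C=C | intermediate
25 | methyl (3R,3aS,6S,7R,7aR)-6-ethenyl-1,6-diethyl-3,4,7-trimethyl-3a,6,7,7a-tetrahydro-3H-indene-7-carboxylate (key-step product) | CCC1=C[C@@H](C)[C@@H]2C(C)=C[C@@](C=C)(CC)[C@](C)(C(=O)OC)[C@@H]12 | intermediate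
26 | iodobenzene | Ic1ccccc1 | starting material
27 | methyl (3R,3aS,6S,7R,7aR)-1,6-diethyl-3,4,7-trimethyl-6-[(E)-2-phenylethenyl]-3a,6,7,7a-tetrahydro-3H-indene-7-carboxylate | CCC1=C[C@@H](C)[C@@H]2C(C)=C[C@@](/C=C/c3ccccc3)(CC)[C@](C)(C(=O)OC)[C@@H]12 | intermediate
28 | sodium salt of 29 (not isolated) | [Na+].CCC1=C[C@@H](C)[C@@H]2C(C)=C[C@@](/C=C/c3ccccc3)(CC)[C@](C)(C([O-])=O)[C@@H]12 | intermediate
29 | 24-nor-spiculoic acid B, (3R,3aS,6S,7R,7aR)-1,6-diethyl-3,4,7-trimethyl-6-[(E)-2-phenylethenyl]-3a,6,7,7a-tetrahydro-3H-indene-7-carboxylic acid | CCC1=C[C@@H](C)[C@@H]2C(C)=C[C@@](/C=C/c3ccccc3)(CC)[C@](C)(C(=O)O)[C@@H]12 | target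

Total step count: 13. Longest linear sequence: 11 steps (steps 1–5 and 8–13); steps 6 and 7 are the side branch to dienol 18.

Steps most likely to fail

Step 11 (key step). The process at risk is the choice between the two diastereotopic vinyl groups of C6. The closure may show little preference, or favour the group that leaves ethyl syn to the ester and so give the C6 epimer; closure between two quaternary carbons may also be slow. The fallback makes C6 stereogenic before ring closure, in the sigmatropic step, and sets out from 16 and 13 and comes back at 27. Suzuki–Miyaura coupling of 16 with commercial (E)-2-phenylethenylboronic acid gives (2Z,4E)-3-ethyl-5-phenylpenta-2,4-dien-1-ol F1. Esterification with 13 under the conditions of step 8 gives the dienyl ester (2Z,4E)-3-ethyl-5-phenylpenta-2,4-dien-1-yl (2S)-2-[(1S,4R,5S)-2-ethyl-4-methyl-5-(prop-1-en-2-yl)cyclopent-2-en-1-yl]propanoate F2. Ireland–Claisen rearrangement under the conditions of step 9 gives (2R,3R,4E)-3-ethenyl-3-ethyl-2-[(1R,4R,5S)-2-ethyl-4-methyl-5-(prop-1-en-2-yl)cyclopent-2-en-1-yl]-2-methyl-5-phenylpent-4-enoic acid F3. Here C6 carries ethyl, vinyl and E-styryl and is set together with C7 through a chair transition state: the ketene acetal geometry expected for LDA in THF (ring substituent syn to the allyloxy oxygen) is paired with the 2Z-dienyl unit, which places styryl pseudoaxial. O-Methylation as in step 10 gives the methyl ester of F3, methyl (2R,3R,4E)-3-ethenyl-3-ethyl-2-[(1R,4R,5S)-2-ethyl-4-methyl-5-(prop-1-en-2-yl)cyclopent-2-en-1-yl]-2-methyl-5-phenylpent-4-enoate F4. Ring-closing metathesis of F4, which has a single vinyl group and a much less reactive 1,2-disubstituted styryl alkene, gives 27 and makes step 12 unnecessary.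

Step 9. The process at risk is the delivery of the dienyl terminus to the π-face of C7: the α-branched ester may enolise slowly, and the facial preference may be low or opposite to the predicted one. In the fallback the methyl group is introduced last, so that iodomethane and not C6 selects the enolate face. This inverts the sense of induction at C7 and removes the need to rearrange an α-branched ester. It sets out from 4 and comes back at 24. Lithium enolate 6, generated from 4 as in step 2, is alkylated with ethyl bromoacetate to give ethyl 2-[(1R,2S,3R)-3-methyl-5-oxo-2-(prop-1-en-2-yl)cyclopentyl]acetate F5. Triflation as in step 3 gives ethyl 2-[(1R,4S,5S)-4-methyl-5-(prop-1-en-2-yl)-2-{[(trifluoromethyl)sulfonyl]oxy}cyclopent-2-en-1-yl]acetate F6, and iron-catalysed ethylation as in step 4 gives ethyl 2-[(1R,4R,5S)-2-ethyl-4-methyl-5-(prop-1-en-2-yl)cyclopent-2-en-1-yl]acetate F7. Saponification gives 2-[(1R,4R,5S)-2-ethyl-4-methyl-5-(prop-1-en-2-yl)cyclopent-2-en-1-yl]acetic acid F8, and esterification with 18 gives (2Z)-3-ethylpenta-2,4-dien-1-yl 2-[(1R,4R,5S)-2-ethyl-4-methyl-5-(prop-1-en-2-yl)cyclopent-2-en-1-yl]acetate F9. Ireland–Claisen rearrangement of this unbranched ester, which forms only the quaternary carbon C6, gives 3-ethenyl-3-ethyl-2-[(1S,4R,5S)-2-ethyl-4-methyl-5-(prop-1-en-2-yl)cyclopent-2-en-1-yl]pent-4-enoic acid F10 as a mixture of C7 epimers. O-Methylation gives its methyl ester, methyl 3-ethenyl-3-ethyl-2-[(1S,4R,5S)-2-ethyl-4-methyl-5-(prop-1-en-2-yl)cyclopent-2-en-1-yl]pent-4-enoate F11. Deprotonation with LDA (THF/DMPU, −78 °C) and C-methylation with iodomethane then create quaternary C7 and lead to 24.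

Step 2. The process at risk is the C-alkylation of a basic lithium enolate by a secondary triflate: proton transfer, elimination to the acrylate or O-alkylation may compete. The fallback reverses the order of the two bond formations on the ring, attaching the side chain by cross-coupling before the conjugate addition. It sets out from 1 and comes back at 7. α-Iodination of 1 (I2, pyridine, CH2Cl2) gives (4R)-2-iodo-4-methylcyclopent-2-en-1-one F12. Palladium-catalysed Negishi-type coupling with the Reformatsky reagent ethyl 2-(bromozincio)propanoate F13, made from ethyl 2-bromopropanoate and zinc, gives ethyl 2-[(3R)-3-methyl-5-oxocyclopent-1-en-1-yl]propanoate F14. Copper-catalysed conjugate addition of 2 anti to the C3 methyl group, followed by protonation and base equilibration of C7a to the trans arrangement, gives 7 together with its propanoate epimer ethyl (2R)-2-[(1S,2S,3R)-3-methyl-5-oxo-2-(prop-1-en-2-yl)cyclopentyl]propanoate F15, which is removed by chromatography.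

Further compounds
F1 | step 11 | (2Z,4E)-3-ethyl-5-phenylpenta-2,4-dien-1-ol | OC/C=C(\C=C\c1ccccc1)CC
F2 | step 11 | (2Z,4E)-3-ethyl-5-phenylpenta-2,4-dien-1-yl (2S)-2-[(1S,4R,5S)-2-ethyl-4-methyl-5-(prop-1-en-2-yl)cyclopent-2-en-1-yl]propanoate | CCC1=C[C@@H](C)[C@H](C(C)=C)[C@H]1[C@H](C)C(=O)OC/C=C(\C=C\c1ccccc1)CC
F3 | step 11 | (2R,3R,4E)-3-ethenyl-3-ethyl-2-[(1R,4R,5S)-2-ethyl-4-methyl-5-(prop-1-en-2-yl)cyclopent-2-en-1-yl]-2-methyl-5-phenylpent-4-enoic acid | CCC1=C[C@@H](C)[C@H](C(C)=C)[C@H]1[C@@](C)(C(=O)O)[C@](CC)(C=C)/C=C/c1ccccc1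
F4 | step 11 | methyl (2R,3R,4E)-3-ethenyl-3-ethyl-2-[(1R,4R,5S)-2-ethyl-4-methyl-5-(prop-1-en-2-yl)cyclopent-2-en-1-yl]-2-methyl-5-phenylpent-4-enoate | CCC1=C[C@@H](C)[C@H](C(C)=C)[C@H]1[C@@](C)(C(=O)OC)[C@](CC)(C=C)/C=C/c1ccccc1
F5 | step 9 | ethyl 2-[(1R,2S,3R)-3-methyl-5-oxo-2-(prop-1-en-2-yl)cyclopentyl]acetate | O=C1C[C@@H](C)[C@H](C(C)=C)[C@H]1CC(=O)OCC
F6 | step 9 | ethyl 2-[(1R,4S,5S)-4-methyl-5-(prop-1-en-2-yl)-2-{[(trifluoromethyl)sulfonyl]oxy}cyclopent-2-en-1-yl]acetate | O=S(=O)(OC1=C[C@@H](C)[C@H](C(C)=C)[C@H]1CC(=O)OCC)C(F)(F)F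
F7 | step 9 | ethyl 2-[(1R,4R,5S)-2-ethyl-4-methyl-5-(prop-1-en-2-yl)cyclopent-2-en-1-yl]acetate | CCC1=C[C@@H](C)[C@H](C(C)=C)[C@H]1CC(=O)OCC
F8 | step 9 | 2-[(1R,4R,5S)-2-ethyl-4-methyl-5-(prop-1-en-2-yl)cyclopent-2-en-1-yl]acetic acid | CCC1=C[C@@H](C)[C@H](C(C)=C)[C@H]1CC(=O)O
F9 | step 9 | (2Z)-3-ethylpenta-2,4-dien-1-yl 2-[(1R,4R,5S)-2-ethyl-4-methyl-5-(prop-1-en-2-yl)cyclopent-2-en-1-yl]acetate | CCC1=C[C@@H](C)[C@H](C(C)=C)[C@H]1CC(=O)OC/C=C(\C=C)CC
F10 | step 9 | 3-ethenyl-3-ethyl-2-[(1S,4R,5S)-2-ethyl-4-methyl-5-(prop-1-en-2-yl)cyclopent-2-en-1-yl]pent-4-enoic acid (both C2 epimers) | CCC1=C[C@@H](C)[C@H](C(C)=C)[C@H]1C(C(=O)O)C(CC)(C=C)C=C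
F11 | step 9 | methyl 3-ethenyl-3-ethyl-2-[(1S,4R,5S)-2-ethyl-4-methyl-5-(prop-1-en-2-yl)cyclopent-2-en-1-yl]pent-4-enoate (both C2 epimers) | CCC1=C[C@@H](C)[C@H](C(C)=C)[C@H]1C(C(=O)OC)C(CC)(C=C)C=C
F12 | step 2 | (4R)-2-iodo-4-methylcyclopent-2-en-1-one | O=C1C[C@@H](C)C=C1I
F13 | step 2 | ethyl 2-(bromozincio)propanoate (Reformatsky reagent) | CCOC(=O)C(C)[Zn]Br
F14 | step 2 | ethyl 2-[(3R)-3-methyl-5-oxocyclopent-1-en-1-yl]propanoate (both epimers at the propanoate carbon) | O=C1C[C@@H](C)C=C1C(C)C(=O)OCC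
F15 | step 2 | ethyl (2R)-2-[(1S,2S,3R)-3-methyl-5-oxo-2-(prop-1-en-2-yl)cyclopentyl]propanoate | O=C1C[C@@H](C)[C@H](C(C)=C)[C@H]1[C@@H](C)C(=O)OCC
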